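**Target:** 2-[(2R,12S)-2,12-diacetoxytridecyl]-4,6-dihydroxybenzoic acid (side-chain carbons numbered C1'–C13' from the ring). CIP check of the given SMILES: C2' = R, C12' = S.

## Retrosynthetic overview

1. Target 21 ⇐ acid 20 by one-pot alkene hydrogenation and O-debenzylation. The CO2H is installed late (Vilsmeier formylation, then Pinnick), so no carboxyl derivative ever sits beside a free C2'–OH and dihydroisocoumarin lactonisation cannot occur.
2. C4'=C5' ⇐ cross-metathesis of homoallylic acetate 11 with (S)-dec-9-en-2-yl acetate 16; C12' comes from (S)-propylene oxide.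
3. Key bond C2'–C3' and the C2' (R) centre ⇐ Brown asymmetric carbonyl allylation of arylacetaldehyde 5 with the allylborane made from 6 and 7.
4. Aldehyde 5 ⇐ one-carbon homologation (methoxymethylene Wittig, hydrolysis) of 3,5-bis(benzyloxy)benzaldehyde 1.
5. Rings: none is built; the benzene ring is carried through from 1.

Assumption: (+)-Ipc2BOMe (the enantiomer made from (−)-α-pinene), 7-bromohept-1-ene and Grubbs II catalyst are taken as commercial.

## Route

Step 1
Reactants: 1 3,5-bis(benzyloxy)benzaldehyde; 2 (methoxymethyl)triphenylphosphonium chloride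
Product: 4 1,3-bis(benzyloxy)-5-(2-methoxyethenyl)benzene (E/Z mixture), via (methoxymethylene)triphenylphosphorane 3 (not isolated)
Conditions: KOtBu, THF, 0 °C → rt
Reagents that add atoms: none
Why: Wittig olefination with the methoxymethylene ylide gives the one-carbon-homologated enol ether; no stereocentre is formed and the E/Z ratio is irrelevant.

Step 2
Reactants: 4 1,3-bis(benzyloxy)-5-(2-methoxyethenyl)benzene
Product: 5 2-[3,5-bis(benzyloxy)phenyl]acetaldehyde
Conditions: 2 M aq. HCl, THF, 50 °C; used crude at once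
Reagents that add atoms: water, O
Why: Acid-catalysed enol ether hydrolysis (C-protonation, hemiacetal collapse) unmasks the arylacetaldehyde, and aryl benzyl ethers are stable to dilute aqueous acid.

Step 3
Reactants: 5 2-[3,5-bis(benzyloxy)phenyl]acetaldehyde; 6 allylmagnesium bromide; 7 (+)-B-methoxydiisopinocampheylborane
Product: 10 (2R)-1-[3,5-bis(benzyloxy)phenyl]pent-4-en-2-ol, via (+)-B-allyldiisopinocampheylborane 8 (not isolated), via diisopinocampheylborinate ester 9 (not isolated)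
Conditions: 6 + 7, Et2O, 0 °C → rt; then 5, −78 °C; then 3 M NaOH, 30% H2O2, rt
Reagents that add atoms: none
Why: Brown asymmetric allylboration (carbonyl allylation) through a closed chair transition state, in which the Ipc groups from (−)-α-pinene deliver the allyl group to the Re face of the aldehyde and so set C2' as R (CH2Ar outranks allyl).

Step 4
Reactants: 10 (2R)-1-[3,5-bis(benzyloxy)phenyl]pent-4-en-2-ol
Product: 11 (2R)-1-[3,5-bis(benzyloxy)phenyl]pent-4-en-2-yl acetate
Conditions: Ac2O, pyridine, DMAP (cat.), CH2Cl2, rt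
Reagents that add atoms: acetic anhydride, CC(=O)OC(C)=O
Why: DMAP-catalysed O-acetylation (nucleophilic acyl substitution) installs the final C2' acetate with retention, before any carboxyl group exists that could lactonise.

Step 5
Reactants: 12 7-bromohept-1-ene; 13 (S)-propylene oxide
Product: 15 (2S)-dec-9-en-2-ol, via hept-6-enylmagnesium bromide 14 (not isolated)
Conditions: Mg, THF; then CuI (10 mol%), 13, −30 °C → rt; then 1 M HCl, 0 °C
Reagents that add atoms: none
Why: Grignard formation followed by Cu(I)-catalysed SN2 epoxide opening at the unsubstituted carbon, so the C12' (S) centre comes untouched from (S)-propylene oxide.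

Step 6
Reactants: 15 (2S)-dec-9-en-2-ol
Product: 16 (2S)-dec-9-en-2-yl acetate
Conditions: Ac2O, pyridine, DMAP (cat.), CH2Cl2, rt
Reagents that add atoms: acetic anhydride, CC(=O)OC(C)=O
Why: DMAP-catalysed O-acetylation installs the final C12' acetate with retention of configuration.

Step 7
Reactants: 11 (2R)-1-[3,5-bis(benzyloxy)phenyl]pent-4-en-2-yl acetate; 16 (2S)-dec-9-en-2-yl acetate
Product: 17 (2R,12S)-1-[3,5-bis(benzyloxy)phenyl]tridec-4-ene-2,12-diyl diacetate (E/Z mixture)
Conditions: Grubbs II (5 mol%), 16 (3 equiv), CH2Cl2, 40 °C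
Reagents that add atoms: none
Why: Olefin cross-metathesis of two unhindered terminal alkenes, driven by loss of ethene and excess 16; neither stereocentre is allylic and the E/Z ratio is irrelevant because the alkene is hydrogenated in step 10.

Step 8
Reactants: 17 (2R,12S)-1-[3,5-bis(benzyloxy)phenyl]tridec-4-ene-2,12-diyl diacetate
Product: 19 (2R,12S)-1-[3,5-bis(benzyloxy)-2-formylphenyl]tridec-4-ene-2,12-diyl diacetate, via aryl iminium chloride 18 (not isolated)
Conditions: POCl3, DMF, 0 → 50 °C; then aq. NaOAc, rt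
Reagents that add atoms: N,N-dimethylformamide, CN(C)C=O; water, O
Why: Vilsmeier–Haack formylation (electrophilic aromatic substitution) goes to the ring position beside the alkyl chain, ortho to one benzyloxy group and para to the other, the usual site for 5-alkylresorcinol diethers; acetates, benzyl ethers and the isolated alkene are inert.

Step 9
Reactants: 19 (2R,12S)-1-[3,5-bis(benzyloxy)-2-formylphenyl]tridec-4-ene-2,12-diyl diacetate
Product: 20 2,4-bis(benzyloxy)-6-[(2R,12S)-2,12-diacetoxytridec-4-en-1-yl]benzoic acid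
Conditions: NaClO2, NaH2PO4, 2-methyl-2-butene (excess), t-BuOH/THF/H2O, 0 °C → rt
Reagents that add atoms: sodium chlorite, [Na+].[O-]Cl=O
Why: Pinnick oxidation converts the hindered aryl aldehyde to the acid under buffered conditions, with 2-methyl-2-butene scavenging HOCl so the electron-rich ring and the alkene are not chlorinated.

Step 10
Reactants: 20 2,4-bis(benzyloxy)-6-[(2R,12S)-2,12-diacetoxytridec-4-en-1-yl]benzoic acid
Product: 21 2-[(2R,12S)-2,12-diacetoxytridecyl]-4,6-dihydroxybenzoic acid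
Conditions: H2 (1 atm), 10% Pd/C, EtOAc, rt
Reagents that add atoms: none
Why: Catalytic hydrogenation saturates the alkene and hydrogenolyses both benzyl ethers in one neutral operation that leaves the secondary acetates and both stereocentres untouched.

## Compound list

1 | 3,5-bis(benzyloxy)benzaldehyde | O=Cc1cc(OCc2ccccc2)cc(OCc2ccccc2)c1 | starting material
2 | (methoxymethyl)triphenylphosphonium chloride | COC[P+](c1ccccc1)(c1ccccc1)c1ccccc1.[Cl-] | starting material
3 | (methoxymethylene)triphenylphosphorane | COC=P(c1ccccc1)(c1ccccc1)c1ccccc1 | intermediate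
4 | 1,3-bis(benzyloxy)-5-(2-methoxyethenyl)benzene (E/Z mixture) | COC=Cc1cc(OCc2ccccc2)cc(OCc2ccccc2)c1 | intermediate
5 | 2-[3,5-bis(benzyloxy)phenyl]acetaldehyde | O=CCc1cc(OCc2ccccc2)cc(OCc2ccccc2)c1 | intermediate
6 | allylmagnesium bromide | C=CC[Mg]Br | starting material
7 | (+)-B-methoxydiisopinocampheylborane (from (−)-α-pinene) | COB([C@H]1C[C@H]2C[C@@H]([C@@H]1C)C2(C)C)[C@H]1C[C@H]2C[C@@H]([C@@H]1C)C2(C)C | starting material
8 | (+)-B-allyldiisopinocampheylborane | C=CCB([C@H]1C[C@H]2C[C@@H]([C@@H]1C)C2(C)C)[C@H]1C[C@H]2C[C@@H]([C@@H]1C)C2(C)C | intermediate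
9 | (2R)-1-[3,5-bis(benzyloxy)phenyl]pent-4-en-2-yl diisopinocampheylborinate | C=CC[C@@H](OB([C@H]1C[C@H]2C[C@@H]([C@@H]1C)C2(C)C)[C@H]1C[C@H]2C[C@@H]([C@@H]1C)C2(C)C)Cc1cc(OCc2ccccc2)cc(OCc2ccccc2)c1 | intermediate
10 | (2R)-1-[3,5-bis(benzyloxy)phenyl]pent-4-en-2-ol | C=CC[C@@H](O)Cc1cc(OCc2ccccc2)cc(OCc2ccccc2)c1 | intermediate
11 | (2R)-1-[3,5-bis(benzyloxy)phenyl]pent-4-en-2-yl acetate | C=CC[C@@H](OC(C)=O)Cc1cc(OCc2ccccc2)cc(OCc2ccccc2)c1 | intermediate
12 | 7-bromohept-1-ene | C=CCCCCCBr | starting material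
13 | (S)-propylene oxide | C[C@H]1CO1 | starting material
14 | hept-6-enylmagnesium bromide | C=CCCCCC[Mg]Br | intermediate
15 | (2S)-dec-9-en-2-ol | C[C@H](O)CCCCCCC=C | intermediate
16 | (2S)-dec-9-en-2-yl acetate | C[C@H](OC(C)=O)CCCCCCC=C | intermediate
17 | (2R,12S)-1-[3,5-bis(benzyloxy)phenyl]tridec-4-ene-2,12-diyl diacetate (E/Z mixture) | C[C@H](OC(C)=O)CCCCCCC=CC[C@@H](OC(C)=O)Cc1cc(OCc2ccccc2)cc(OCc2ccccc2)c1 | intermediate
18 | N-{[2,4-bis(benzyloxy)-6-[(2R,12S)-2,12-diacetoxytridec-4-en-1-yl]phenyl]methylidene}-N-methylmethanaminium chloride | C[C@H](OC(C)=O)CCCCCCC=CC[C@@H](OC(C)=O)Cc1cc(OCc2ccccc2)cc(OCc2ccccc2)c1C=[N+](C)C.[Cl-] | intermediate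
19 | (2R,12S)-1-[3,5-bis(benzyloxy)-2-formylphenyl]tridec-4-ene-2,12-diyl diacetate | C[C@H](OC(C)=O)CCCCCCC=CC[C@@H](OC(C)=O)Cc1cc(OCc2ccccc2)cc(OCc2ccccc2)c1C=O | intermediate
20 | 2,4-bis(benzyloxy)-6-[(2R,12S)-2,12-diacetoxytridec-4-en-1-yl]benzoic acid | C[C@H](OC(C)=O)CCCCCCC=CC[C@@H](OC(C)=O)Cc1cc(OCc2ccccc2)cc(OCc2ccccc2)c1C(=O)O | intermediate
21 | 2-[(2R,12S)-2,12-diacetoxytridecyl]-4,6-dihydroxybenzoic acid | CC(=O)O[C@H](CCCCCCCCC[C@H](C)OC(C)=O)Cc1cc(O)cc(O)c1C(=O)O | target

## Summary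

Total step count: 10. Longest linear sequence: 8 steps (1 → 2 → 3 → 4 → 7 → 8 → 9 → 10); steps 5–6 form the side branch.

Steps most likely to fail, each with a fallback:

Step 3. Aldehyde 5 is enolisable and self-condenses easily, so yield and ee of the allylboration are at risk. The fallback sets out from 5 and comes back at 10. Wittig methylenation (Ph3P=CH2, THF, −78 → 0 °C) gives 1-allyl-3,5-bis(benzyloxy)benzene F1. Epoxidation with mCPBA (CH2Cl2, NaHCO3) gives racemic 2-[3,5-bis(benzyloxy)benzyl]oxirane F2. Jacobsen hydrolytic kinetic resolution ((S,S)-(salen)Co(III)OAc, 0.55 equiv H2O) leaves (S)-2-[3,5-bis(benzyloxy)benzyl]oxirane F3 in high ee. Vinylmagnesium bromide with catalytic CuI (THF, −30 °C) opens F3 at the CH2 terminus and gives 10; the stereocentre then comes from the resolution and not from the allylborane.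

Step 7. Cross-metathesis of two terminal alkenes is statistical, so homodimers and incomplete conversion can cut the yield. The fallback sets out from 10 and 15 and comes back at 17, using a temporary silicon tether. Alcohol 15 with excess iPr2SiCl2 and imidazole gives chloro[(2S)-dec-9-en-2-yloxy]diisopropylsilane F4 (excess dichlorosilane removed in vacuo, not purified). F4 silylates 10 (imidazole, DMAP, CH2Cl2) to give {[(2R)-1-[3,5-bis(benzyloxy)phenyl]pent-4-en-2-yl]oxy}{[(2S)-dec-9-en-2-yl]oxy}diisopropylsilane F5. Ring-closing metathesis (Grubbs II, 2 mM in CH2Cl2, 40 °C) closes the 14-membered cyclic diisopropylsilylene acetal F6 without a homodimer problem. TBAF (THF) releases (2R,12S)-1-[3,5-bis(benzyloxy)phenyl]tridec-4-ene-2,12-diol F7, and Ac2O/pyridine/DMAP converts it to 17.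

Step 8. The Vilsmeier reaction may give some of the isomer formylated between the two benzyloxy groups, or be sluggish on the advanced intermediate. The fallback sets out from 17 and comes back at 20. Iodination with NIS (cat. TFA, MeCN, 0 °C; the arene is far more nucleophilic than the isolated alkene) gives (2R,12S)-1-[3,5-bis(benzyloxy)-2-iodophenyl]tridec-4-ene-2,12-diyl diacetate F8. Pd-catalysed hydroxycarbonylation (Pd(OAc)2, HCO2Li/Ac2O as CO source, iPr2NEt, LiCl, DMF, 80 °C) then gives acid 20 directly, bypassing 19 and the Pinnick oxidation.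

## Further compounds

F1 | step 3 | 1-allyl-3,5-bis(benzyloxy)benzene | C=CCc1cc(OCc2ccccc2)cc(OCc2ccccc2)c1
F2 | step 3 | rac-2-[3,5-bis(benzyloxy)benzyl]oxirane | C(c1cc(OCc2ccccc2)cc(OCc2ccccc2)c1)C1CO1
F3 | step 3 | (S)-2-[3,5-bis(benzyloxy)benzyl]oxirane | C(c1cc(OCc2ccccc2)cc(OCc2ccccc2)c1)[C@H]1CO1
F4 | step 7 | chloro[(2S)-dec-9-en-2-yloxy]diisopropylsilane | C[C@H](O[Si](Cl)(C(C)C)C(C)C)CCCCCCC=C
F5 | step 7 | {[(2R)-1-[3,5-bis(benzyloxy)phenyl]pent-4-en-2-yl]oxy}{[(2S)-dec-9-en-2-yl]oxy}diisopropylsilane | C=CC[C@@H](O[Si](C(C)C)(C(C)C)O[C@@H](C)CCCCCCC=C)Cc1cc(OCc2ccccc2)cc(OCc2ccccc2)c1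
F6 | step 7 | 14-membered cyclic diisopropylsilylene acetal of (2R,12S)-1-[3,5-bis(benzyloxy)phenyl]tridec-4-ene-2,12-diol | C[C@H]1CCCCCCC=CC[C@H](Cc2cc(OCc3ccccc3)cc(OCc3ccccc3)c2)O[Si](C(C)C)(C(C)C)O1
F7 | step 7 | (2R,12S)-1-[3,5-bis(benzyloxy)phenyl]tridec-4-ene-2,12-diol | C[C@H](O)CCCCCCC=CC[C@@H](O)Cc1cc(OCc2ccccc2)cc(OCc2ccccc2)c1
F8 | step 8 | (2R,12S)-1-[3,5-bis(benzyloxy)-2-iodophenyl]tridec-4-ene-2,12-diyl diacetate | C[C@H](OC(C)=O)CCCCCCC=CC[C@@H](OC(C)=O)Cc1cc(OCc2ccccc2)cc(OCc2ccccc2)c1I
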